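**Retrosynthetic overview**

1. The last operation (one pot) disconnects three bonds: the O1–C2 bond of the dihydropyranone ring, and the C3–C4 and O1–C2 bonds of the coumarin lactone ring. This leads back to an isochromene quinone methide, a linear ynone β-keto ester carrying an R-configured secondary tosylate, and pyrrolidine as a traceless relay.
2. Enabling feature: the dihydropyranone is a cyclic vinylogous ester. Its ring oxygen O1 is the carbonyl oxygen of the ketone carbon C6 (the carbon bonded to coumarin C3), and its C4 carbonyl can be carried as an alkyne carbon (C4≡C5). Once an amine has added to C4, that oxygen lies five atoms from C2 and displaces a sulfonate there (6-exo-tet, inversion), while the CH2 between C6 and the ester carbon becomes coumarin C3.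
3. The quinone methide hides the aldehyde carbon (future coumarin C4) and the side-chain hydroxyl in a temporary pyran ring that the key step opens again. It comes from 2-bromo-4,6-dimethoxybenzaldehyde by aryllithium opening of (2R,3R)-2,3-epoxybutane, Mitsunobu inversion, demethylation and orthoformate cyclisation.
4. The ynone β-keto ester comes from (2R)-pent-4-yn-2-ol (chiral pool) by tosylation, Weinreb acylation of the acetylide and Claisen-type acylation of ethyl acetate.
5. Ring order: benzene ring (purchased); temporary pyran ring (step 6); dihydropyranone ring (step 10, first event); coumarin lactone ring (step 10, second event, with opening of the temporary ring).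

Key step: step 10

Remark: the quinone methide made in step 6 equilibrates with its hydrate and its ethoxy acetal in hydroxylic media; it is drawn as the quinone methide and is used at once.

**Route**

Step 1
Reactants: 1 2-bromo-4,6-dimethoxybenzaldehyde
Product: 2 1-bromo-3,5-dimethoxy-2-methylbenzene
Conditions: Et3SiH, CF3CO2H, CH2Cl2, 0 °C to rt
Reagents that add atoms: none
Why: Ionic hydrogenation: the protonated aldehyde takes up hydride from Et3SiH, the benzylic trifluoroacetate ionises to a cation stabilised by the ortho and para methoxy groups and a second hydride transfer should give the methyl group, with the aryl bromide untouched and no stereocentre involved.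

Step 2
Reactants: 2 1-bromo-3,5-dimethoxy-2-methylbenzene; 3 (2R,3R)-2,3-dimethyloxirane
Product: 5 (2R,3R)-3-(3,5-dimethoxy-2-methylphenyl)butan-2-ol, via aryllithium 4 (not isolated)
Conditions: n-BuLi, THF, −78 °C; then 3, BF3·OEt2, −78 °C; H2O
Reagents that add atoms: none
Why: Bromine–lithium exchange gives aryllithium 4, which opens the C2-symmetric epoxide in a BF3-assisted SN2 reaction (anti opening, a single regioisomer by symmetry), so the attacked carbon is inverted and the other retained, which sets the benzylic centre as R and should give the (2R,3R)-alcohol.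

Step 3
Reactants: 5 (2R,3R)-3-(3,5-dimethoxy-2-methylphenyl)butan-2-ol
Product: 6 (2S,3R)-3-(3,5-dimethoxy-2-methylphenyl)butan-2-yl 4-nitrobenzoate
Conditions: 4-nitrobenzoic acid, PPh3, DIAD, toluene, 0 °C to rt
Reagents that add atoms: 4-nitrobenzoic acid, O=C(O)c1ccc(cc1)[N+](=O)[O-]
Why: Mitsunobu reaction: the alkoxyphosphonium ion is displaced by 4-nitrobenzoate in an SN2 step with inversion, which turns the carbinol centre from R into S and completes the (2S,3R) side chain, while the ester shields this oxygen in the next step.

Step 4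
Reactants: 6 (2S,3R)-3-(3,5-dimethoxy-2-methylphenyl)butan-2-yl 4-nitrobenzoate
Product: 7 (2S,3R)-3-(3,5-dihydroxy-2-methylphenyl)butan-2-yl 4-nitrobenzoate
Conditions: BBr3, CH2Cl2, −78 to 0 °C; then MeOH, H2O
Reagents that add atoms: none
Why: Lewis-acid cleavage of aryl methyl ethers: BBr3 complexes each ether oxygen and bromide removes the methyl group by SN2 at carbon, while the electron-poor secondary ester is not ionised at low temperature and so guards the carbinol centre against neighbouring-aryl participation.

Step 5
Reactants: 7 (2S,3R)-3-(3,5-dihydroxy-2-methylphenyl)butan-2-yl 4-nitrobenzoate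
Product: 8 (2S,3R)-3-(3,5-dihydroxy-2-methylphenyl)butan-2-ol
Conditions: K2CO3 (0.2 equiv), MeOH, rt
Reagents that add atoms: none
Why: Base-catalysed transesterification of the activated 4-nitrobenzoate at its acyl carbon should free the secondary alcohol with retention, since the C–O bond of the stereocentre is not broken.

Step 6
Reactants: 8 (2S,3R)-3-(3,5-dihydroxy-2-methylphenyl)butan-2-ol
Product: 10 (3S,4R)-8-hydroxy-3,4,5-trimethyl-3,4-dihydro-6H-isochromen-6-one, via ethoxy acetal 9 (not isolated)
Conditions: HC(OEt)3, CF3CO2H (cat.), MeCN, 0 °C to rt; then evaporation from toluene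
Reagents that add atoms: triethyl orthoformate, CCOC(OCC)OCC
Why: Oxa-Pictet–Spengler-type cyclisation with an orthoester: the side-chain hydroxyl exchanges onto the orthoformate, the tethered dialkoxycarbenium ion attacks the ring carbon ortho to the side chain and para to a hydroxyl through a six-membered transition state, and loss of ethanol from acetal 9 should give the quinone methide with both stereocentres untouched.

Step 7
Reactants: 11 (2R)-pent-4-yn-2-ol
Product: 12 (2R)-pent-4-yn-2-yl 4-methylbenzenesulfonate
Conditions: TsCl, pyridine, 0 °C to rt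
Reagents that add atoms: 4-methylbenzenesulfonyl chloride, Cc1ccc(cc1)S(Cl)(=O)=O
Why: O-Sulfonylation with retention gives the R-configured tosylate, a leaving group without acidic α-hydrogens that should survive the lithium bases of the next two steps at −78 °C.

Step 8
Reactants: 12 (2R)-pent-4-yn-2-yl 4-methylbenzenesulfonate
Product: 14 (2R)-6-[methoxy(methyl)amino]-6-oxohex-4-yn-2-yl 4-methylbenzenesulfonate, via lithium acetylide 13 (not isolated)
Conditions: LiN(iPr)2, THF, −78 °C; then ClC(O)N(OMe)Me, −78 °C
Reagents that add atoms: N-methoxy-N-methylcarbamoyl chloride, CON(C)C(Cl)=O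
Why: Deprotonation of the terminal alkyne and acyl substitution of the carbamoyl chloride by lithium acetylide 13 should give the alkynyl Weinreb amide, the secondary tosylate being neither displaced nor eliminated at −78 °C.

Step 9
Reactants: 14 (2R)-6-[methoxy(methyl)amino]-6-oxohex-4-yn-2-yl 4-methylbenzenesulfonate
Product: 15 ethyl (7R)-7-[(4-methylbenzenesulfonyl)oxy]-3-oxooct-4-ynoate
Conditions: EtOAc, LiN(iPr)2, THF, −78 °C; then 14, −78 °C; 1 M HCl
Reagents that add atoms: ethyl acetate, CCOC(C)=O
Why: Claisen-type acylation: the lithium enolate of ethyl acetate adds to the Weinreb amide carbonyl to give a chelated tetrahedral adduct that cannot react twice and should collapse on acidic work-up to the β-keto ester, the tosylate stereocentre staying untouched.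

Step 10
Reactants: 15 ethyl (7R)-7-[(4-methylbenzenesulfonyl)oxy]-3-oxooct-4-ynoate; 10 (3S,4R)-8-hydroxy-3,4,5-trimethyl-3,4-dihydro-6H-isochromen-6-one
Product: 19 7-hydroxy-5-[(2R,3S)-3-hydroxybutan-2-yl]-6-methyl-3-[(2S)-2-methyl-4-oxo-3,4-dihydro-2H-pyran-6-yl]-2H-chromen-2-one, via enaminone 16 (not isolated), via pyranylidene iminium tosylate 17 (not isolated), via coumarinyl iminium tosylate 18 (not isolated)
Conditions: pyrrolidine (1.0 equiv), MeCN, 0 to 60 °C; then 10, NaOAc (0.2 equiv), 60 °C; then AcOH, H2O, rt
Reagents that add atoms: water, O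
Why: Proposed new method: pyrrolidine adds to the ynone of 15 (aza-Michael addition) to give the E-configured vinylogous amide 16, whose carbonyl oxygen is a strong neutral nucleophile held cis to the CH2CH(OTs)CH3 arm and displaces the secondary tosylate in a 6-exo-tet SN2 closure, which forms the O1–C2 bond of the dihydropyranone ring in iminium salt 17. The closest known reaction types are the O-alkylation of enaminones by alkyl sulfonates or trialkyloxonium salts and the closure of 3-sulfonyloxypropyl amides to 5,6-dihydro-4H-1,3-oxazines; because the displacement is a backside attack, the new stereocentre is controlled only by the chiral-pool tosylate, R in 15 becoming S in the ring. The iminium group then acidifies the CH2CO2Et group, and with catalytic NaOAc the derived push–pull dienamine adds through that carbon to C1 of quinone methide 10 (1,6-addition, the usual mode for enamines and 1,3-dicarbonyl compounds with quinone methides). Attack of the neighbouring phenol on the ethyl ester (6-exo-trig lactonisation) closes the coumarin ring, and E1cB loss of the isochromene oxygen from the former C1 opens the temporary ring, creates the coumarin C3=C4 bond and frees the side-chain alcohol of 18 with its two stereocentres untouched; aqueous acetic acid then hydrolyses the iminium group to the pyranone C4 ketone and returns pyrrolidine. The step needs O- over C-alkylation and no erosion at the new centre, which are secured because the enaminone has no N–H, because exactly one equivalent of amine is consumed by the ynone so that no base ionises the ester methylene before ring closure, because a homopropargylic and later allylic tosylate cannot undergo the E1cB elimination open to a β-sulfonyloxy ketone, and because the acetate buffer removes only the doubly activated exocyclic proton and not the ring CH2 beside the iminium carbon, whose loss would open the ring by a retro-6π path.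

**Compound list**

1 | 2-bromo-4,6-dimethoxybenzaldehyde | COc1cc(Br)c(C=O)c(OC)c1 | starting material
2 | 1-bromo-3,5-dimethoxy-2-methylbenzene | COc1cc(Br)c(C)c(OC)c1 | intermediate
3 | (2R,3R)-2,3-dimethyloxirane | C[C@H]1O[C@@H]1C | starting material
4 | (3,5-dimethoxy-2-methylphenyl)lithium | [Li]c1cc(OC)cc(OC)c1C | intermediate
5 | (2R,3R)-3-(3,5-dimethoxy-2-methylphenyl)butan-2-ol | COc1cc(OC)c(C)c(c1)[C@@H](C)[C@@H](C)O | intermediate
6 | (2S,3R)-3-(3,5-dimethoxy-2-methylphenyl)butan-2-yl 4-nitrobenzoate | COc1cc(OC)c(C)c(c1)[C@@H](C)[C@H](C)OC(=O)c1ccc(cc1)[N+](=O)[O-] | intermediate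
7 | (2S,3R)-3-(3,5-dihydroxy-2-methylphenyl)butan-2-yl 4-nitrobenzoate | Oc1cc(O)c(C)c(c1)[C@@H](C)[C@H](C)OC(=O)c1ccc(cc1)[N+](=O)[O-] | intermediate
8 | (2S,3R)-3-(3,5-dihydroxy-2-methylphenyl)butan-2-ol | Oc1cc(O)c(C)c(c1)[C@@H](C)[C@H](C)O | intermediate
9 | (3S,4R)-1-ethoxy-3,4,5-trimethyl-3,4-dihydro-1H-isochromene-6,8-diol (both epimers at C1) | CCOC1O[C@@H](C)[C@H](C)c2c(C)c(O)cc(O)c12 | intermediate
10 | (3S,4R)-8-hydroxy-3,4,5-trimethyl-3,4-dihydro-6H-isochromen-6-one | C[C@H]1[C@@H](C2=C(C)C(=O)C=C(O)C2=CO1)C | intermediate
11 | (2R)-pent-4-yn-2-ol | C#CC[C@@H](C)O | starting material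
12 | (2R)-pent-4-yn-2-yl 4-methylbenzenesulfonate | C#CC[C@@H](C)OS(=O)(=O)c1ccc(C)cc1 | intermediate
13 | lithium (4R)-4-[(4-methylbenzenesulfonyl)oxy]pent-1-yn-1-ide | [Li]C#CC[C@@H](C)OS(=O)(=O)c1ccc(C)cc1 | intermediate
14 | (2R)-6-[methoxy(methyl)amino]-6-oxohex-4-yn-2-yl 4-methylbenzenesulfonate | CON(C)C(=O)C#CC[C@@H](C)OS(=O)(=O)c1ccc(C)cc1 | intermediate
15 | ethyl (7R)-7-[(4-methylbenzenesulfonyl)oxy]-3-oxooct-4-ynoate | CCOC(=O)CC(=O)C#CC[C@@H](C)OS(=O)(=O)c1ccc(C)cc1 | intermediate
16 | ethyl (4E,7R)-7-[(4-methylbenzenesulfonyl)oxy]-3-oxo-5-(pyrrolidin-1-yl)oct-4-enoate | CCOC(=O)CC(=O)/C=C(/N1CCCC1)C[C@@H](C)OS(=O)(=O)c1ccc(C)cc1 | intermediate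
17 | 1-[(2S)-6-(2-ethoxy-2-oxoethyl)-2-methyl-2,3-dihydro-4H-pyran-4-ylidene]pyrrolidin-1-ium 4-methylbenzenesulfonate | CCOC(=O)CC1=CC(=[N+]2CCCC2)C[C@H](C)O1.Cc1ccc(cc1)S(=O)(=O)[O-] | intermediate
18 | 1-[(2S)-6-{7-hydroxy-5-[(2R,3S)-3-hydroxybutan-2-yl]-6-methyl-2-oxo-2H-chromen-3-yl}-2-methyl-2,3-dihydro-4H-pyran-4-ylidene]pyrrolidin-1-ium 4-methylbenzenesulfonate | Cc1c(O)cc2oc(=O)c(C3=CC(=[N+]4CCCC4)C[C@H](C)O3)cc2c1[C@@H](C)[C@H](C)O.Cc1ccc(cc1)S(=O)(=O)[O-] | intermediate
19 | 7-hydroxy-5-[(2R,3S)-3-hydroxybutan-2-yl]-6-methyl-3-[(2S)-2-methyl-4-oxo-3,4-dihydro-2H-pyran-6-yl]-2H-chromen-2-one | Cc1c(O)cc2oc(=O)c(C3=CC(=O)C[C@H](C)O3)cc2c1[C@@H](C)[C@H](C)O | target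

**Step count and risks**

Total step count: 10. Longest linear sequence: 7 steps (steps 1 to 6, then step 10); the second branch is steps 7 to 9.

Steps most likely to fail:

1. Step 10 (labelled step). Three processes may go wrong:
 - The O-cyclisation may be slow, so that C-alkylation through the ester methylene, or attack of the ester enol on the enaminone carbon, takes over.
 - The new centre may be partly lost if the ring CH2 beside the iminium carbon is deprotonated and the ring opens and recloses.
 - The quinone methide may self-condense before it is intercepted, or the fused lactone adduct may resist opening of the temporary ring.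

 The fallback uses known reaction types only, sets out from 10 and comes back at 19. Knoevenagel condensation and lactonisation of 10 with ethyl acetoacetate (piperidine, EtOH) should give 3-acetyl-7-hydroxy-5-[(2R,3S)-3-hydroxybutan-2-yl]-6-methyl-2H-chromen-2-one F1. Silylation of both hydroxyls (TBSCl, imidazole, DMF) should give 3-acetyl-7-{[tert-butyl(dimethyl)silyl]oxy}-5-[(2R,3S)-3-{[tert-butyl(dimethyl)silyl]oxy}butan-2-yl]-6-methyl-2H-chromen-2-one F2. Soft enolisation of the acetyl group (MgBr2·OEt2, iPr2NEt, CH2Cl2) and C-acylation with 1-[(3S)-3-{[tert-butyl(dimethyl)silyl]oxy}butanoyl]-1H-benzotriazole F3 (made from the commercial silyloxy acid with 1H-benzotriazole and SOCl2) should give the diketone 7-{[tert-butyl(dimethyl)silyl]oxy}-5-[(2R,3S)-3-{[tert-butyl(dimethyl)silyl]oxy}butan-2-yl]-3-[(5S)-5-{[tert-butyl(dimethyl)silyl]oxy}-3-oxohexanoyl]-6-methyl-2H-chromen-2-one F4. HF·pyridine in MeCN followed by catalytic TsOH removes the three silyl groups, and the freed 5-hydroxy-1,3-diketone cyclises and dehydrates to 19. In this fallback the pyranone is closed through its other C–O bond by attack of the S-configured hydroxyl on the ketone, so the chiral-pool centre is retained.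

2. Step 6. The electrophile may attack the ring carbon between the two hydroxyls (poor positional selectivity), and the quinone methide may condense with itself or with unreacted triol under acid. The fallback sets out from 8 and comes back at 10. Oxa-Pictet–Spengler cyclisation of 8 with dimethoxymethane (BF3·OEt2, CH2Cl2) should give (3S,4R)-3,4,5-trimethyl-3,4-dihydro-1H-isochromene-6,8-diol F5, and benzylic dehydrogenation with DDQ (1 equiv, dioxane) should convert it into 10.

3. Step 3. The electron-rich aryl ring may participate at the activated carbinol carbon (phenonium ion), which would give retention or aryl shift, and elimination may compete. The fallback sets out from 5 and comes back at 6. Oxidation with Dess–Martin periodinane (NaHCO3, CH2Cl2) should give (3R)-3-(3,5-dimethoxy-2-methylphenyl)butan-2-one F6. Reduction with LiBH(sBu)3 (THF, −78 °C), with hydride delivered anti to the aryl group under 1,2-induction, should give (2S,3R)-3-(3,5-dimethoxy-2-methylphenyl)butan-2-ol F7. Acylation with 4-nitrobenzoyl chloride in pyridine gives 6.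

Further compounds
F1 | step 10 | 3-acetyl-7-hydroxy-5-[(2R,3S)-3-hydroxybutan-2-yl]-6-methyl-2H-chromen-2-one | Cc1c(O)cc2oc(=O)c(C(C)=O)cc2c1[C@@H](C)[C@H](C)O
F2 | step 10 | 3-acetyl-7-{[tert-butyl(dimethyl)silyl]oxy}-5-[(2R,3S)-3-{[tert-butyl(dimethyl)silyl]oxy}butan-2-yl]-6-methyl-2H-chromen-2-one | Cc1c(O[Si](C)(C)C(C)(C)C)cc2oc(=O)c(C(C)=O)cc2c1[C@@H](C)[C@H](C)O[Si](C)(C)C(C)(C)C
F3 | step 10 | 1-[(3S)-3-{[tert-butyl(dimethyl)silyl]oxy}butanoyl]-1H-benzotriazole | C[C@@H](CC(=O)n1nnc2ccccc12)O[Si](C)(C)C(C)(C)C
F4 | step 10 | 7-{[tert-butyl(dimethyl)silyl]oxy}-5-[(2R,3S)-3-{[tert-butyl(dimethyl)silyl]oxy}butan-2-yl]-3-[(5S)-5-{[tert-butyl(dimethyl)silyl]oxy}-3-oxohexanoyl]-6-methyl-2H-chromen-2-one | Cc1c(O[Si](C)(C)C(C)(C)C)cc2oc(=O)c(C(=O)CC(=O)C[C@H](C)O[Si](C)(C)C(C)(C)C)cc2c1[C@@H](C)[C@H](C)O[Si](C)(C)C(C)(C)C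
F5 | step 6 | (3S,4R)-3,4,5-trimethyl-3,4-dihydro-1H-isochromene-6,8-diol | C1O[C@@H](C)[C@H](C)c2c(C)c(O)cc(O)c12
F6 | step 3 | (3R)-3-(3,5-dimethoxy-2-methylphenyl)butan-2-one | COc1cc(OC)c(C)c(c1)[C@@H](C)C(C)=O
F7 | step 3 | (2S,3R)-3-(3,5-dimethoxy-2-methylphenyl)butan-2-ol | COc1cc(OC)c(C)c(c1)[C@@H](C)[C@H](C)O
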